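**Remark on the chemistry.** Benzofuran numbering is used (O1, C2, C3, C3a, C4–C7, C7a); ring C atoms are primed, C1' being bonded to C2. The side-chain methine is R as drawn. Compound 25 is expected as a mixture of C2 epimers, and both are carried on.

## The problem

The target is a 2-arylbenzofuran. Ring A is a phloroglucinol-type benzene with free hydroxyls at C4 and C6 and an (R)-3-methylbut-3-en-2-yl group at C7; it is fused to furan ring B. C2 carries ring C, a resorcinol-type arene with a prenyl group at C2', a free hydroxyl at C3' and a 2,2-dimethylchromane annulated across C5'/C6'. Ring C is therefore flanked on both sides of the C2–C1' bond by carbon substituents, so any step that forms this bond, or attacks a carbonyl on C1', meets a di-ortho-substituted arene. The only stereocentre is the benzylic, allylic methine of the C7 side chain. No second stereocentre can relay to it, so it must be set by a reagent or by chirality transfer and then kept away from enolisation, ionisation and hydride abstraction. Ring A also poses a differentiation problem: C7 lies between two oxygens, of which the one at C7a ends in the furan, while the one at C6 and the remote one at C4 end as free phenols. Late reagents are restricted: the isopropenyl/C6–OH and prenyl/C3'–OH pairs cyclise under acid, the three alkenes exclude hydrogenolysis, and the electron-rich phenols are easily oxidised, so the last deprotection should be fluoride on silyl ethers. The feature that opens a short way to ring B is the C3–C3a bond: if the C7a oxygen carries a 1-(ring C)vinyl group, its lone pair, the vinyl π bond and the C7a–C3a π bond form a six-electron system, and C3a is the only ortho carbon of that oxygen that still bears hydrogen, because C7 is occupied.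

## Retrosynthesis

**O–Si bonds and the C2=C3 unsaturation.** Target 27 is taken back to its tris(tert-butyldimethylsilyl) ether 26. Silyl ethers are preferred to alkyl or acetal ethers because fluoride leaves the two alkene/phenol pairs uncyclised, and to esters because a second ester would not survive carbonyl methylenation. Ether 26 is taken back to the 2,3-dihydrobenzofuran 25 by adding two hydrogens across C2–C3. This costs one oxidation in the forward direction, but 25 is the direct product of a ring closure that needs no functional group at C3a, and the configuration at C2 becomes irrelevant.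

**C3–C3a (key cut).** Opening ring B of 25 at C3–C3a gives the aryl vinyl ether 23, in which rings A and C are joined only through O1 and C2; the forward reaction is a photochemical closure through ylide 24. The neighbouring cuts are weaker here. Cutting C2–C1' asks for a cross-coupling at a carbon with two ortho substituents. Cutting O1–C2 or C2=C3 needs a halogen or a carbon substituent installed first at C3a of the chiral ring A fragment. The C3–C3a cut needs only the hydrogen already there, and since C7 is blocked there is no choice of ortho carbon. The forward step must close faster than the side-chain and prenyl alkenes react under irradiation.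

**Enol ether C=CH2 and ester C–O.** The C=CH2 of 23 is traced to the carbonyl of aryl ester 22, and the ester is cut to phenol 11 and acid 20 (used as chloride 21). This replaces vinylation of a hindered phenol by an acylation: C2 arrives with ring C as the carboxyl carbon, and C3 comes from the methylenating reagent. The two fragments are of similar size, so the route is convergent here. The forward steps must acylate a phenol next to a branched substituent with a di-ortho-substituted aroyl chloride and methylenate the shielded ester carbonyl without acid.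

**Side-chain terminus of ring A.** Phenol 11 comes from acetate 10, 10 from methyl ketone 9, and 9 from the (E)-alkene 7 through ozonide 8. This detour is the price of making the stereocentre by a sigmatropic shift. Chirality is relayed through a [3,3] transition state only from a stereogenic carbinol carbon, which ends as the distal alkene carbon; that carbon therefore cannot be the CH2 of the target and must be trimmed by one carbon. The acetate is needed because a free phenol next to the ketone would close to a hemiketal and on to a benzofuran. The forward steps must cleave the alkene without touching the arene and methylenate an epimerisable α-aryl ketone without base.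

**C7–side-chain bond and ether C–O.** Acetate 7 is the trapped form of phenol 6, which is cut by a retro-Claisen step to the aryl allyl ether 5. Ether 5 is cut at C–O to phenol 2 and allylic alcohol 4, which come from phloroglucinol 1 and enone 3. In 5 the two ortho carbons are equivalent, and the rearrangement frees exactly the oxygen that must later carry the vinyl group while the other two stay silylated. Ring A is thus differentiated without selective protection, and the benzylic configuration follows from that of 4. The forward demand is clean inversion in the etherification and clean suprafacial transfer in the rearrangement.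

**Ring C adjustments and chromane C–O.** Acid 20 comes from hydroxy acid 18 through silyl ester 19, and 18 from methyl ester 17. The chromane C–O bond of 17 is cut to the symmetric diprenyl resorcinol 16, so both ortho substituents of ring C have the same origin. The cost is that 16 has two equivalent prenyl/hydroxyl pairs and the closure must be stopped after one. The ester must be cleaved at the methyl carbon because its carbonyl is shielded.

**Aryl–CH2 bonds of ring C.** The two aryl–CH2 bonds of 16 are cut by two retro-Claisen steps to the bis(1,1-dimethylallyl) ether 15, which comes from bis(propargyl) ether 14 and so from methyl 3,5-dihydroxybenzoate 12 and chloroalkyne 13. This is preferred to direct C-prenylation, which would have to discriminate C2/C6 from C4 and carbon from oxygen. In the rearrangement the tertiary ether delivers a normal prenyl group to an ortho carbon, and both the ester and the second oxygen direct it to the carbon next to the ester. The forward step must achieve this regiochemistry twice.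

## Roads not taken

**Alternative 1:** Ring A is cut at C7–C7a and C5–C6 and built by benzannulation. Heating the cyclobutenone A2 with the siloxyalkyne A3, which already carries the stereocentre, would give phenol A1 through a vinylketene cascade.
- Merit: A1 has three differently substituted oxygens with the free hydroxyl next to the side chain. In this respect it is better than the chosen route, which needs a statistical bis-silylation (step 1) and an acetate detour (steps 4–7), and the stereocentre never passes through a sigmatropic shift.
- Weak points: A3 must be made enantiopure, and its propargylic, allylic stereocentre would have to survive strongly basic ynolate chemistry during its preparation. A2 and A3 are both multistep. The reaction supplies only a ring A phenol; ring B and the hindered bond to ring C remain to be made.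
- Comparison: the chosen plan sets against it a stereocentre of predictable configuration from a catalytic reduction, ring A differentiation from the symmetry of 5, and a ring B closure that is part of the plan.

**Alternative 2:** Ring A is cut at C4–C5 and formed last by a polyketide-type Claisen condensation. Base would convert the methyl ketone of furan A5 into its enolate, which attacks the furan-3-carboxylate; enolisation aromatises ring A and gives A4, the target with one methoxymethyl ether on ring C.
- Merit: ring A arrives with both phenols free, with no protecting group on ring A, no oxidant and no photochemistry. In these respects it is better than the chosen plan.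
- Weak points: A5 is a 2,3,5-trisubstituted furan that already carries the hindered ring C and a side arm with the stereocentre next to an epimerisable, doubly activated carbon, so its synthesis is long. The furan ester is a poor electrophile. The final acetal cleavage needs acid, the condition under which the prenyl/phenol and isopropenyl/phenol pairs cyclise.
- Comparison: the chosen plan sets against it a precursor assembled from two simple arenes by an ester bond and an endgame that uses only fluoride.

**Alternative 3:** Ring B is cut at C2=C3 and closed by an acyl Wittig reaction. Et3N would deprotonate phosphonium salt A7, and the ylide condenses with the neighbouring aryl ester carbonyl to give A6, which is identical with 26.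
- Merit: the benzofuran forms at the right oxidation level from the same two fragments (11 and 21), with no irradiation and no quinone oxidant. Its precedent for 2-arylbenzofurans is firmer than that of the chosen key step.
- Weak points: C3a must first receive a one-carbon unit (formylation, reduction, phosphonium salt formation), the last under acid that threatens the isopropenyl/phenol pair and the aryl silyl ethers.
- Comparison: the step count from 11 to 26 is the same, four in each case. The chosen plan needs no substituent at C3a and no acid, and it takes C3 from the methylenating reagent, but it is less secure. Alternative 3 is therefore kept as the fallback for the key step.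

Key step: step 16

## Route

**Step 1**
Reactants: 1 phloroglucinol
Product: 2 3,5-bis(tert-butyldimethylsilyloxy)phenol
Conditions: TBSCl (2.0 equiv), imidazole, DMF, 0 °C to rt; chromatography, other silyl ethers desilylated and recycled
Reagents that add atoms: tert-butyldimethylsilyl chloride, CC(C)(C)[Si](C)(C)Cl
Why: Silyl ether formation by substitution at silicon under imidazole catalysis; the three hydroxyls are equivalent, so the bis-ether forms statistically, which is acceptable for the cheapest compound of the route.

**Step 2**
Reactants: 3 (E)-3-methylpent-3-en-2-one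
Product: 4 (2R,3E)-3-methylpent-3-en-2-ol
Conditions: (S)-2-methyl-CBS-oxazaborolidine (10 mol %), catecholborane, PhMe, −78 °C; aq. NaOH work-up
Reagents that add atoms: none
Why: Corey–Bakshi–Shibata reduction; the trisubstituted alkenyl group acts as the large substituent and methyl as the small one, so hydride should go to the face that gives the R carbinol, as with aryl methyl ketones and this catalyst antipode, and 1,2-reduction is favoured at low temperature.

**Step 3**
Reactants: 2 3,5-bis(tert-butyldimethylsilyloxy)phenol; 4 (2R,3E)-3-methylpent-3-en-2-ol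
Product: 5 1-[(2S,3E)-3-methylpent-3-en-2-yl]oxy-3,5-bis(tert-butyldimethylsilyloxy)benzene
Conditions: PPh3, DIAD, PhMe, 0 °C to rt
Reagents that add atoms: none
Why: Mitsunobu etherification; the phenol displaces the activated secondary allylic oxyphosphonium group by SN2 with inversion (R alcohol to S ether), and the substituted alkene terminus disfavours the SN2' pathway.

**Step 4**
Reactants: 5 1-[(2S,3E)-3-methylpent-3-en-2-yl]oxy-3,5-bis(tert-butyldimethylsilyloxy)benzene
Product: 7 3,5-bis(tert-butyldimethylsilyloxy)-2-[(2R,3E)-3-methylpent-3-en-2-yl]phenyl acetate, via Claisen phenol 6 (not isolated)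
Conditions: Eu(fod)3 (10 mol %; fod = 6,6,7,7,8,8,8-heptafluoro-2,2-dimethyloctane-3,5-dionate), CHCl3, 50 °C; then Ac2O, Et3N, DMAP (cat.), rt
Reagents that add atoms: acetic anhydride, CC(=O)OC(C)=O
Why: Aromatic Claisen rearrangement ([3,3]) catalysed by the trivalent europium Lewis acid through a chair transition state with the carbinol methyl pseudo-equatorial, which forms the E alkene and turns the S carbinol carbon into the R benzylic carbon; both ortho carbons of 5 are equivalent, and the freed phenol is acetylated in the same flask so that it can neither enter the abnormal Claisen pathway nor add to the ketone of step 5.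

**Step 5**
Reactants: 7 3,5-bis(tert-butyldimethylsilyloxy)-2-[(2R,3E)-3-methylpent-3-en-2-yl]phenyl acetate
Product: 9 3,5-bis(tert-butyldimethylsilyloxy)-2-[(2S)-3-oxobutan-2-yl]phenyl acetate, via ozonide 8 (not isolated)
Conditions: O3, CH2Cl2, −78 °C, stopped at the first excess of ozone; then PPh3, −78 °C to rt
Reagents that add atoms: ozone, [O-][O+]=O
Why: Ozonolysis (Criegee mechanism) of the only alkene, which is trisubstituted and should react far faster than the arene; reduction of the ozonide gives the methyl ketone and acetaldehyde without acid or base, so the stereocentre is untouched (its descriptor becomes S only because acetyl outranks aryl).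

**Step 6**
Reactants: 9 3,5-bis(tert-butyldimethylsilyloxy)-2-[(2S)-3-oxobutan-2-yl]phenyl acetate
Product: 10 3,5-bis(tert-butyldimethylsilyloxy)-2-[(2R)-3-methylbut-3-en-2-yl]phenyl acetate
Conditions: Zn, CH2Br2, TiCl4, THF–CH2Cl2, 0 °C to rt
Reagents that add atoms: dibromomethane, BrCBr
Why: Lombardo–Takai methylenation; the non-basic zinc–titanium methylene reagent converts hindered, enolisable ketones into 1,1-disubstituted alkenes without epimerising the α-carbon and leaves the aryl acetate alone.

**Step 7**
Reactants: 10 3,5-bis(tert-butyldimethylsilyloxy)-2-[(2R)-3-methylbut-3-en-2-yl]phenyl acetate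
Product: 11 3,5-bis(tert-butyldimethylsilyloxy)-2-[(2R)-3-methylbut-3-en-2-yl]phenol
Conditions: i-Bu2AlH (2.5 equiv), CH2Cl2, −78 °C; aq. potassium sodium tartrate
Reagents that add atoms: none
Why: Reductive cleavage of the aryl acetate by hydride (acyl substitution, then reduction of the aldehyde); aryl silyl ethers and the alkene are inert, and neither acid nor hydroxide comes near the phenol that flanks the isopropenyl group.

**Step 8**
Reactants: 12 methyl 3,5-dihydroxybenzoate; 13 3-chloro-3-methylbut-1-yne
Product: 14 methyl 3,5-bis[(2-methylbut-3-yn-2-yl)oxy]benzoate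
Conditions: 13 (2.6 equiv), DBU, CuCl2·2H2O (1 mol %), MeCN, 0 °C
Reagents that add atoms: none
Why: Copper-catalysed propargylic etherification of phenols with a tertiary propargylic chloride, which goes through a copper acetylide/allenylidene and so forms the tertiary ether that a direct SN2 alkylation cannot give.

**Step 9**
Reactants: 14 methyl 3,5-bis[(2-methylbut-3-yn-2-yl)oxy]benzoate
Product: 15 methyl 3,5-bis[(2-methylbut-3-en-2-yl)oxy]benzoate
Conditions: H2 (1 atm), Pd/CaCO3 poisoned with Pb(OAc)2, quinoline, EtOAc, rt
Reagents that add atoms: none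
Why: Lindlar semihydrogenation of both terminal alkynes; the poisoned catalyst stops at the vinyl stage.

**Step 10**
Reactants: 15 methyl 3,5-bis[(2-methylbut-3-en-2-yl)oxy]benzoate
Product: 16 methyl 3,5-dihydroxy-2,6-bis(3-methylbut-2-en-1-yl)benzoate
Conditions: PhNEt2, 140 °C, argon
Reagents that add atoms: none
Why: Twofold aromatic Claisen rearrangement of the 1,1-dimethylallyl ethers, which delivers normal prenyl groups; each shift is expected at the ortho carbon next to the ester rather than at C4, because a meta acceptor directs the migration towards itself and a meta oxygen donor directs it para to itself, and both effects point to the same carbon.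

**Step 11**
Reactants: 16 methyl 3,5-dihydroxy-2,6-bis(3-methylbut-2-en-1-yl)benzoate
Product: 17 methyl 7-hydroxy-2,2-dimethyl-6-(3-methylbut-2-en-1-yl)chromane-5-carboxylate
Conditions: Amberlyst 15, CH2Cl2, rt, stopped at partial conversion; recovered 16 recycled
Reagents that add atoms: none
Why: Acid-catalysed Markovnikov hydroalkoxylation (6-endo closure of the phenol onto the protonated prenyl group) gives the 2,2-dimethylchromane; the two prenyl/hydroxyl pairs are equivalent, so closing one is a statistical desymmetrisation run to partial conversion.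

**Step 12**
Reactants: 17 methyl 7-hydroxy-2,2-dimethyl-6-(3-methylbut-2-en-1-yl)chromane-5-carboxylate
Product: 18 7-hydroxy-2,2-dimethyl-6-(3-methylbut-2-en-1-yl)chromane-5-carboxylic acid
Conditions: EtSNa (4 equiv), DMF, 100 °C; then dilute HCl, 0 °C, to pH 4
Reagents that add atoms: none
Why: SN2 dealkylation of the methyl ester by thiolate at the methyl carbon, chosen because the carbonyl of this di-ortho-substituted benzoate is shielded from hydroxide; the basic medium keeps the o-prenylphenol from cyclising.

**Step 13**
Reactants: 18 7-hydroxy-2,2-dimethyl-6-(3-methylbut-2-en-1-yl)chromane-5-carboxylic acid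
Product: 20 7-(tert-butyldimethylsilyloxy)-2,2-dimethyl-6-(3-methylbut-2-en-1-yl)chromane-5-carboxylic acid, via silyl ester 19 (not isolated)
Conditions: TBSCl (2.5 equiv), imidazole, DMF, rt; then THF–H2O–AcOH, rt
Reagents that add atoms: tert-butyldimethylsilyl chloride, CC(C)(C)[Si](C)(C)Cl
Why: Silylation of phenol and carboxylic acid, then selective hydrolysis of the much more labile silyl ester, the usual way to silylate the phenol of a hydroxy acid.

**Step 14**
Reactants: 20 7-(tert-butyldimethylsilyloxy)-2,2-dimethyl-6-(3-methylbut-2-en-1-yl)chromane-5-carboxylic acid; 11 3,5-bis(tert-butyldimethylsilyloxy)-2-[(2R)-3-methylbut-3-en-2-yl]phenol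
Product: 22 3,5-bis(tert-butyldimethylsilyloxy)-2-[(2R)-3-methylbut-3-en-2-yl]phenyl 7-(tert-butyldimethylsilyloxy)-2,2-dimethyl-6-(3-methylbut-2-en-1-yl)chromane-5-carboxylate, via acid chloride 21 (not isolated)
Conditions: 20, 1-chloro-N,N,2-trimethylprop-1-en-1-amine (1.1 equiv), CH2Cl2, 0 °C to rt; then added to 11, NaH, THF, 0 °C to rt
Reagents that add atoms: none
Why: The α-chloroenamine converts the hindered acid into its chloride under neutral conditions, so no HCl can add to the prenyl group; the di-ortho-substituted aroyl chloride, which reacts through an acylium-like transition state, then acylates the preformed sodium phenoxide of 11 (nucleophilic acyl substitution).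

**Step 15**
Reactants: 22 3,5-bis(tert-butyldimethylsilyloxy)-2-[(2R)-3-methylbut-3-en-2-yl]phenyl 7-(tert-butyldimethylsilyloxy)-2,2-dimethyl-6-(3-methylbut-2-en-1-yl)chromane-5-carboxylate
Product: 23 5-{1-[3,5-bis(tert-butyldimethylsilyloxy)-2-[(2R)-3-methylbut-3-en-2-yl]phenoxy]ethenyl}-7-(tert-butyldimethylsilyloxy)-2,2-dimethyl-6-(3-methylbut-2-en-1-yl)chromane
Conditions: Cp2TiMe2 (3 equiv), PhMe, 70 °C, dark; filtration through basic Al2O3
Reagents that add atoms: dimethyltitanocene, C[Ti+2]C.c1cc[cH-]c1.c1cc[cH-]c1
Why: Petasis methylenation; thermolysis of Cp2TiMe2 gives Cp2Ti=CH2, which adds to the ester carbonyl to an oxatitanacyclobutane that collapses to the enol ether, a titanium methylidene olefination established for aryl benzoates; the reagent is non-basic and leaves silyl ethers and unstrained alkenes alone.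

**Step 16**
Reactants: 23 5-{1-[3,5-bis(tert-butyldimethylsilyloxy)-2-[(2R)-3-methylbut-3-en-2-yl]phenoxy]ethenyl}-7-(tert-butyldimethylsilyloxy)-2,2-dimethyl-6-(3-methylbut-2-en-1-yl)chromane
Product: 25 4,6-bis(tert-butyldimethylsilyloxy)-2-[7-(tert-butyldimethylsilyloxy)-2,2-dimethyl-6-(3-methylbut-2-en-1-yl)chroman-5-yl]-7-[(2R)-3-methylbut-3-en-2-yl]-2,3-dihydrobenzofuran (C2 epimers), via carbonyl ylide 24 (not isolated)
Conditions: hν (300 nm lamps, quartz), degassed MeCN (2 mM), solid NaHCO3, rt
Reagents that add atoms: none
Why: Excitation of the aryl vinyl ether brings the oxygen lone pair, the vinyl π bond and the C7a–C3a π bond of ring A into a six-electron system that closes in the conrotatory, excited-state-allowed sense and forms the C3–C3a bond, giving carbonyl ylide 24 whose carbanion end at C2 is benzylic to ring C. A suprafacial 1,4-hydrogen shift from C3a to C2 (or protonation at C2 and loss of the C3a proton) restores the aromaticity of ring A and gives 25. The closest known reaction type is the heteroatom-directed photoarylation of aryl vinyl ethers, documented mainly for 2-aryloxyenones, where the same bond forms and the same ylide-to-dihydrobenzofuran hydrogen shift follows; here an aryl group takes the place of the carbonyl group at the ylide carbon. Ring B, the only ring formed, is five-membered and closes by electrocyclisation and not by a polar exo or endo attack. The new stereocentre at C2 is not controlled and need not be, because step 17 removes it. The selectivity required is between the two ortho carbons of the C7a oxygen, and the substrate secures it: C7 bears the side chain, so closure there cannot be followed by a hydrogen shift and reverts, and the same substituent turns the vinyl group towards C3a. Degassing prevents trapping of 24 by oxygen, and the solid base keeps the acid-labile enol ether from hydrolysing.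

**Step 17**
Reactants: 25 4,6-bis(tert-butyldimethylsilyloxy)-2-[7-(tert-butyldimethylsilyloxy)-2,2-dimethyl-6-(3-methylbut-2-en-1-yl)chroman-5-yl]-7-[(2R)-3-methylbut-3-en-2-yl]-2,3-dihydrobenzofuran (C2 epimers)
Product: 26 4,6-bis(tert-butyldimethylsilyloxy)-2-[7-(tert-butyldimethylsilyloxy)-2,2-dimethyl-6-(3-methylbut-2-en-1-yl)chroman-5-yl]-7-[(2R)-3-methylbut-3-en-2-yl]benzofuran
Conditions: DDQ (1.1 equiv), PhH, rt
Reagents that add atoms: none
Why: DDQ dehydrogenation of a 2-aryl-2,3-dihydrobenzofuran: hydride abstraction from C3, whose cation is stabilised by the three oxygen substituents of ring A and whose C–H bonds are held perpendicular to the ring, then loss of the C2 proton; the side-chain methine is as electron-rich but keeps its C–H bond in the plane of ring A between the two ortho substituents, which should make it slow to react.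

**Step 18**
Reactants: 26 4,6-bis(tert-butyldimethylsilyloxy)-2-[7-(tert-butyldimethylsilyloxy)-2,2-dimethyl-6-(3-methylbut-2-en-1-yl)chroman-5-yl]-7-[(2R)-3-methylbut-3-en-2-yl]benzofuran
Product: 27 2-[7-hydroxy-2,2-dimethyl-6-(3-methylbut-2-en-1-yl)chroman-5-yl]-7-[(2R)-3-methylbut-3-en-2-yl]benzofuran-4,6-diol
Conditions: Bu4NF (3.5 equiv), AcOH (3.5 equiv), THF, 0 °C, argon
Reagents that add atoms: none
Why: Fluoride cleavage of the three aryl silyl ethers by substitution at silicon; the acetic acid buffer keeps the phenoxides protonated, and no acid strong enough to cyclise the prenyl or isopropenyl group onto a neighbouring phenol is present.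

## Compound list

1 | phloroglucinol (benzene-1,3,5-triol) | Oc1cc(O)cc(O)c1 | starting material
2 | 3,5-bis(tert-butyldimethylsilyloxy)phenol | Oc1cc(O[Si](C)(C)C(C)(C)C)cc(O[Si](C)(C)C(C)(C)C)c1 | intermediate
3 | (E)-3-methylpent-3-en-2-one | C/C=C(C)/C(C)=O | starting material
4 | (2R,3E)-3-methylpent-3-en-2-ol | C/C=C(C)/[C@@H](C)O | intermediate
5 | 1-[(2S,3E)-3-methylpent-3-en-2-yl]oxy-3,5-bis(tert-butyldimethylsilyloxy)benzene | C/C=C(C)/[C@H](C)Oc1cc(O[Si](C)(C)C(C)(C)C)cc(O[Si](C)(C)C(C)(C)C)c1 | intermediate
6 | 3,5-bis(tert-butyldimethylsilyloxy)-2-[(2R,3E)-3-methylpent-3-en-2-yl]phenol | C/C=C(C)/[C@@H](C)c1c(O)cc(O[Si](C)(C)C(C)(C)C)cc1O[Si](C)(C)C(C)(C)C | intermediate (not isolated)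
7 | 3,5-bis(tert-butyldimethylsilyloxy)-2-[(2R,3E)-3-methylpent-3-en-2-yl]phenyl acetate | C/C=C(C)/[C@@H](C)c1c(OC(C)=O)cc(O[Si](C)(C)C(C)(C)C)cc1O[Si](C)(C)C(C)(C)C | intermediate
8 | ozonide of 7 (3,5-dimethyl-1,2,4-trioxolane carrying the (1S)-1-arylethyl group at C3; mixture at the two trioxolane carbons) | CC1OOC(C)([C@@H](C)c2c(OC(C)=O)cc(O[Si](C)(C)C(C)(C)C)cc2O[Si](C)(C)C(C)(C)C)O1 | intermediate (not isolated)
9 | 3,5-bis(tert-butyldimethylsilyloxy)-2-[(2S)-3-oxobutan-2-yl]phenyl acetate | CC(=O)[C@@H](C)c1c(OC(C)=O)cc(O[Si](C)(C)C(C)(C)C)cc1O[Si](C)(C)C(C)(C)C | intermediate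
10 | 3,5-bis(tert-butyldimethylsilyloxy)-2-[(2R)-3-methylbut-3-en-2-yl]phenyl acetate | C=C(C)[C@@H](C)c1c(OC(C)=O)cc(O[Si](C)(C)C(C)(C)C)cc1O[Si](C)(C)C(C)(C)C | intermediate
11 | 3,5-bis(tert-butyldimethylsilyloxy)-2-[(2R)-3-methylbut-3-en-2-yl]phenol | C=C(C)[C@@H](C)c1c(O)cc(O[Si](C)(C)C(C)(C)C)cc1O[Si](C)(C)C(C)(C)C | intermediate
12 | methyl 3,5-dihydroxybenzoate | COC(=O)c1cc(O)cc(O)c1 | starting material
13 | 3-chloro-3-methylbut-1-yne | C#CC(C)(C)Cl | starting material
14 | methyl 3,5-bis[(2-methylbut-3-yn-2-yl)oxy]benzoate | COC(=O)c1cc(OC(C)(C)C#C)cc(OC(C)(C)C#C)c1 | intermediate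
15 | methyl 3,5-bis[(2-methylbut-3-en-2-yl)oxy]benzoate | COC(=O)c1cc(OC(C)(C)C=C)cc(OC(C)(C)C=C)c1 | intermediate
16 | methyl 3,5-dihydroxy-2,6-bis(3-methylbut-2-en-1-yl)benzoate | COC(=O)c1c(CC=C(C)C)c(O)cc(O)c1CC=C(C)C | intermediate
17 | methyl 7-hydroxy-2,2-dimethyl-6-(3-methylbut-2-en-1-yl)chromane-5-carboxylate | COC(=O)c1c(CC=C(C)C)c(O)cc2OC(C)(C)CCc12 | intermediate
18 | 7-hydroxy-2,2-dimethyl-6-(3-methylbut-2-en-1-yl)chromane-5-carboxylic acid | OC(=O)c1c(CC=C(C)C)c(O)cc2OC(C)(C)CCc12 | intermediate
19 | tert-butyldimethylsilyl 7-(tert-butyldimethylsilyloxy)-2,2-dimethyl-6-(3-methylbut-2-en-1-yl)chromane-5-carboxylate | CC(C)(C)[Si](C)(C)OC(=O)c1c(CC=C(C)C)c(O[Si](C)(C)C(C)(C)C)cc2OC(C)(C)CCc12 | intermediate (not isolated)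
20 | 7-(tert-butyldimethylsilyloxy)-2,2-dimethyl-6-(3-methylbut-2-en-1-yl)chromane-5-carboxylic acid | OC(=O)c1c(CC=C(C)C)c(O[Si](C)(C)C(C)(C)C)cc2OC(C)(C)CCc12 | intermediate
21 | 7-(tert-butyldimethylsilyloxy)-2,2-dimethyl-6-(3-methylbut-2-en-1-yl)chromane-5-carbonyl chloride | ClC(=O)c1c(CC=C(C)C)c(O[Si](C)(C)C(C)(C)C)cc2OC(C)(C)CCc12 | intermediate (not isolated)
22 | 3,5-bis(tert-butyldimethylsilyloxy)-2-[(2R)-3-methylbut-3-en-2-yl]phenyl 7-(tert-butyldimethylsilyloxy)-2,2-dimethyl-6-(3-methylbut-2-en-1-yl)chromane-5-carboxylate | C=C(C)[C@@H](C)c1c(O[Si](C)(C)C(C)(C)C)cc(O[Si](C)(C)C(C)(C)C)cc1OC(=O)c1c(CC=C(C)C)c(O[Si](C)(C)C(C)(C)C)cc2OC(C)(C)CCc12 | intermediate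
23 | 5-{1-[3,5-bis(tert-butyldimethylsilyloxy)-2-[(2R)-3-methylbut-3-en-2-yl]phenoxy]ethenyl}-7-(tert-butyldimethylsilyloxy)-2,2-dimethyl-6-(3-methylbut-2-en-1-yl)chromane | C=C(C)[C@@H](C)c1c(O[Si](C)(C)C(C)(C)C)cc(O[Si](C)(C)C(C)(C)C)cc1OC(=C)c1c(CC=C(C)C)c(O[Si](C)(C)C(C)(C)C)cc2OC(C)(C)CCc12 | intermediate
24 | carbonyl ylide from 23 (C3–C3a bond formed, C3a sp3 with hydrogen, O1 oxonium doubly bonded to C7a, carbanion at C2) | C=C(C)[C@@H](C)C1=C(O[Si](C)(C)C(C)(C)C)C=C(O[Si](C)(C)C(C)(C)C)C2C[C-](c3c(CC=C(C)C)c(O[Si](C)(C)C(C)(C)C)cc4OC(C)(C)CCc34)[O+]=C12 | intermediate (not isolated)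
25 | 4,6-bis(tert-butyldimethylsilyloxy)-2-[7-(tert-butyldimethylsilyloxy)-2,2-dimethyl-6-(3-methylbut-2-en-1-yl)chroman-5-yl]-7-[(2R)-3-methylbut-3-en-2-yl]-2,3-dihydrobenzofuran (C2 epimers) | C=C(C)[C@@H](C)c1c(O[Si](C)(C)C(C)(C)C)cc(O[Si](C)(C)C(C)(C)C)c2c1OC(c1c(CC=C(C)C)c(O[Si](C)(C)C(C)(C)C)cc3OC(C)(C)CCc13)C2 | intermediate
26 | 4,6-bis(tert-butyldimethylsilyloxy)-2-[7-(tert-butyldimethylsilyloxy)-2,2-dimethyl-6-(3-methylbut-2-en-1-yl)chroman-5-yl]-7-[(2R)-3-methylbut-3-en-2-yl]benzofuran | C=C(C)[C@@H](C)c1c(O[Si](C)(C)C(C)(C)C)cc(O[Si](C)(C)C(C)(C)C)c2cc(-c3c(CC=C(C)C)c(O[Si](C)(C)C(C)(C)C)cc4OC(C)(C)CCc34)oc12 | intermediate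
27 | 2-[7-hydroxy-2,2-dimethyl-6-(3-methylbut-2-en-1-yl)chroman-5-yl]-7-[(2R)-3-methylbut-3-en-2-yl]benzofuran-4,6-diol | C=C(C)[C@@H](C)c1c(O)cc(O)c2cc(-c3c(CC=C(C)C)c(O)cc4c3CCC(C)(C)O4)oc12 | target

## Step count and risk

Total: 18 steps. Longest linear sequence: 11 steps (steps 1, 3–7 and 14–18 from 1; equally steps 8–18 from 12).

**Step 16 (key step).** The closure may be inefficient. Ring C is twisted out of conjugation with the vinyl group by its two ortho substituents and the ylide has no carbonyl group, so the excited state may relax, or the ylide may revert, faster than the hydrogen shift. Competing photoreactions are a di-π-methane-type rearrangement of the 3-arylbutene unit and a [2+2] addition between the enol ether and the neighbouring isopropenyl group. The fallback closes ring B by an acyl Wittig reaction; it sets out from 11 and returns at 26. Magnesium-mediated ortho-formylation of 11 (MgCl2, Et3N, paraformaldehyde, MeCN, reflux) can only reach the future C3a and gives the salicylaldehyde F1. NaBH4 gives the benzylic alcohol F2, and PPh3·HBr in MeCN gives the phosphonium bromide F3. Acylation of F3 with 21 and Et3N in toluene gives the O-aroyl phosphonium salt F4, whose ylide closes onto the ester carbonyl on heating and gives 26 directly.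

**Step 15.** Methylenation may be slow or fail. The ester plane of a di-ortho-substituted benzoate is perpendicular to ring C, so the prenyl and chromane methylenes shield both faces of the carbonyl; long heating then favours decomposition of the reagent or loss of aryloxide from the oxatitanacycle. The fallback forms the enol ether C–O bond by cross-coupling; it sets out from 20 and returns at 23. MeLi (Et2O, 0 °C) converts 20 into the methyl ketone F5. KN(SiMe3)2 and PhNTf2 give the enol triflate F6. Coupling of F6 with 11 using Pd2(dba)3, 2-(di-tert-butylphosphino)biphenyl and K3PO4 in toluene (zerovalent palladium catalysis) gives 23.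

**Step 17.** Over-oxidation may occur by hydride abstraction at the prenyl methylene of ring C, at C4 of the chromane or at the side-chain methine, all of which are benzylic to oxygenated rings. The fallback reaches 26 without a dihydro stage by reductive carbonyl coupling; it sets out from 11 and returns at 26. Aldehyde F1, made as in the fallback to step 16, is acylated with 21 (NaH, THF) to the aldehyde ester F7. Low-valent titanium (TiCl3, Zn, DME, reflux) couples the aldehyde and ester carbonyls in an intramolecular McMurry-type reaction and gives 26.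

**Step 4.** Configuration may be partly lost if the Lewis acid ionises the electron-rich aryl allyl ether to a phenoxide/allyl cation pair that recombines without memory, or if a boat transition state competes. The fallback gives up chirality transfer; it sets out from 2 and returns at 11. Mitsunobu etherification of 2 with (E)-2-methylbut-2-en-1-ol gives the achiral ether F8. Thermal Claisen rearrangement (PhNEt2, 160 °C) gives the racemic phenol F9, which already has the correct side chain, so steps 5–7 are not needed. Resolution of F9 by preparative chromatography on a chiral stationary phase gives 11.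

**Step 10.** Part of the migration may go to C4, between the two oxygens, or the tertiary ethers may lose isoprene on heating. The fallback blocks C4; it sets out at the stage of 12, whose commercially available bromo derivative, methyl 4-bromo-3,5-dihydroxybenzoate F10, is used in its place, and returns at 16. Etherification with 13 as in step 8 gives the bis(propargyl) ether F11. Semihydrogenation as in step 9 gives the bis(1,1-dimethylallyl) ether F12. Heating as in step 10 can then only give the bromo diprenyl resorcinol F13. Hydrodebromination with Pd(OAc)2, PPh3 and HCO2H–Et3N in DMF gives 16.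

## Further compounds

F1 | step 16 | 2-hydroxy-4,6-bis(tert-butyldimethylsilyloxy)-3-[(2R)-3-methylbut-3-en-2-yl]benzaldehyde | C=C(C)[C@@H](C)c1c(O[Si](C)(C)C(C)(C)C)cc(O[Si](C)(C)C(C)(C)C)c(C=O)c1O
F2 | step 16 | {2-hydroxy-4,6-bis(tert-butyldimethylsilyloxy)-3-[(2R)-3-methylbut-3-en-2-yl]phenyl}methanol | C=C(C)[C@@H](C)c1c(O[Si](C)(C)C(C)(C)C)cc(O[Si](C)(C)C(C)(C)C)c(CO)c1O
F3 | step 16 | {2-hydroxy-4,6-bis(tert-butyldimethylsilyloxy)-3-[(2R)-3-methylbut-3-en-2-yl]benzyl}triphenylphosphonium bromide | C=C(C)[C@@H](C)c1c(O[Si](C)(C)C(C)(C)C)cc(O[Si](C)(C)C(C)(C)C)c(C[P+](c2ccccc2)(c2ccccc2)c2ccccc2)c1O.[Br-]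
F4 | step 16 | O-aroyl derivative of F3 (phenol oxygen acylated by the ring C carboxylic acid) | C=C(C)[C@@H](C)c1c(O[Si](C)(C)C(C)(C)C)cc(O[Si](C)(C)C(C)(C)C)c(C[P+](c2ccccc2)(c2ccccc2)c2ccccc2)c1OC(=O)c1c(CC=C(C)C)c(O[Si](C)(C)C(C)(C)C)cc2OC(C)(C)CCc12.[Br-]
F5 | step 15 | 1-[7-(tert-butyldimethylsilyloxy)-2,2-dimethyl-6-(3-methylbut-2-en-1-yl)chroman-5-yl]ethan-1-one | CC(=O)c1c(CC=C(C)C)c(O[Si](C)(C)C(C)(C)C)cc2OC(C)(C)CCc12
F6 | step 15 | 1-[7-(tert-butyldimethylsilyloxy)-2,2-dimethyl-6-(3-methylbut-2-en-1-yl)chroman-5-yl]ethenyl trifluoromethanesulfonate | C=C(OS(=O)(=O)C(F)(F)F)c1c(CC=C(C)C)c(O[Si](C)(C)C(C)(C)C)cc2OC(C)(C)CCc12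
F7 | step 17 | 2-formyl-3,5-bis(tert-butyldimethylsilyloxy)-6-[(2R)-3-methylbut-3-en-2-yl]phenyl 7-(tert-butyldimethylsilyloxy)-2,2-dimethyl-6-(3-methylbut-2-en-1-yl)chromane-5-carboxylate | C=C(C)[C@@H](C)c1c(O[Si](C)(C)C(C)(C)C)cc(O[Si](C)(C)C(C)(C)C)c(C=O)c1OC(=O)c1c(CC=C(C)C)c(O[Si](C)(C)C(C)(C)C)cc2OC(C)(C)CCc12
F8 | step 4 | 1-[(2E)-2-methylbut-2-en-1-yl]oxy-3,5-bis(tert-butyldimethylsilyloxy)benzene | C/C=C(\C)COc1cc(O[Si](C)(C)C(C)(C)C)cc(O[Si](C)(C)C(C)(C)C)c1
F9 | step 4 | racemic 3,5-bis(tert-butyldimethylsilyloxy)-2-(3-methylbut-3-en-2-yl)phenol | C=C(C)C(C)c1c(O)cc(O[Si](C)(C)C(C)(C)C)cc1O[Si](C)(C)C(C)(C)C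
F10 | step 10 | methyl 4-bromo-3,5-dihydroxybenzoate | COC(=O)c1cc(O)c(Br)c(O)c1
F11 | step 10 | methyl 4-bromo-3,5-bis[(2-methylbut-3-yn-2-yl)oxy]benzoate | COC(=O)c1cc(OC(C)(C)C#C)c(Br)c(OC(C)(C)C#C)c1
F12 | step 10 | methyl 4-bromo-3,5-bis[(2-methylbut-3-en-2-yl)oxy]benzoate | COC(=O)c1cc(OC(C)(C)C=C)c(Br)c(OC(C)(C)C=C)c1
F13 | step 10 | methyl 4-bromo-3,5-dihydroxy-2,6-bis(3-methylbut-2-en-1-yl)benzoate | COC(=O)c1c(CC=C(C)C)c(O)c(Br)c(O)c1CC=C(C)C
A1 | alternative 1 | 5-(allyloxy)-2-[(2R)-3-methylbut-3-en-2-yl]-3-(triisopropylsilyloxy)phenol | C=C(C)[C@@H](C)c1c(O[Si](C(C)C)(C(C)C)C(C)C)cc(OCC=C)cc1O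
A2 | alternative 1 | 3-(allyloxy)cyclobut-2-en-1-one | C=CCOC1=CC(=O)C1
A3 | alternative 1 | triisopropyl{[(3R)-3,4-dimethylpent-4-en-1-yn-1-yl]oxy}silane | C=C(C)[C@@H](C)C#CO[Si](C(C)C)(C(C)C)C(C)C
A4 | alternative 2 | 2-[7-(methoxymethoxy)-2,2-dimethyl-6-(3-methylbut-2-en-1-yl)chroman-5-yl]-7-[(2R)-3-methylbut-3-en-2-yl]benzofuran-4,6-diol | C=C(C)[C@@H](C)c1c(O)cc(O)c2cc(-c3c(CC=C(C)C)c(OCOC)cc4OC(C)(C)CCc34)oc12
A5 | alternative 2 | methyl 2-[(4S)-4,5-dimethyl-2-oxohex-5-en-3-yl]-5-[7-(methoxymethoxy)-2,2-dimethyl-6-(3-methylbut-2-en-1-yl)chroman-5-yl]furan-3-carboxylate (C3 of the side arm undefined) | COC(=O)c1cc(-c2c(CC=C(C)C)c(OCOC)cc3OC(C)(C)CCc23)oc1C(C(C)=O)[C@H](C)C(C)=C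
A6 | alternative 3 | tris(tert-butyldimethylsilyl) ether of the target (identical with 26) | C=C(C)[C@@H](C)c1c(O[Si](C)(C)C(C)(C)C)cc(O[Si](C)(C)C(C)(C)C)c2cc(-c3c(CC=C(C)C)c(O[Si](C)(C)C(C)(C)C)cc4OC(C)(C)CCc34)oc12
A7 | alternative 3 | {2-(aroyloxy)-4,6-bis(tert-butyldimethylsilyloxy)-3-[(2R)-3-methylbut-3-en-2-yl]benzyl}triphenylphosphonium bromide (aroyl = ring C carbonyl; same structure as F4) | C=C(C)[C@@H](C)c1c(O[Si](C)(C)C(C)(C)C)cc(O[Si](C)(C)C(C)(C)C)c(C[P+](c2ccccc2)(c2ccccc2)c2ccccc2)c1OC(=O)c1c(CC=C(C)C)c(O[Si](C)(C)C(C)(C)C)cc2OC(C)(C)CCc12.[Br-]
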